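Assumptions on the chemistry: compounds 8 and 9 are carried as mixtures of the two C7 carbinol epimers, because C7 becomes the ketone. The ligand in step 2 is written as (S,S), the hand expected to give the R acid; if a first run shows the opposite sense, the (R,R) ligand is used.

## Analysis of the target

CNP0234761.1 is a tetrahydrofuran lignan built on a single oxolane ring, numbered here O1, C2, C3, C4 and C5. C2 carries a 3-hydroxy-4-methoxyphenyl group, C3 a hydroxymethyl group (C6) and C4 a 3-hydroxy-4-methoxybenzoyl group whose ketone carbon is C7. The three stereocentres are contiguous, (2S,3R,4S), and all-trans: the aryl group is trans to the hydroxymethyl arm, which is in turn trans to the aroyl group. C4 lies alpha to the aryl ketone and is the only centre that can be equilibrated, whereas C2 is a 4-methoxybenzylic ether carbon that is sensitive to acid, hydrogenolysis and hydride abstraction. The C6 hydroxyl can add to C7 whenever the C3 and C4 substituents are cis, and the two phenols need protection against base and oxidants. Because the two aryl rings are identical, the difficulty lies in telling their benzylic carbons apart: C2 is an ether carbon inside the ring, C7 a ketone outside it. The strategy rests on this difference: in an open-chain precursor in which C7 is already a ketone and C2 is still a methylene group, only the C2–H bonds are benzylic to an electron-rich ring, so a hydride-abstracting oxidant should act at C2 alone, and the C5 hydroxyl is the only one that can reach the resulting cation through a five-membered ring.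

## Retrosynthetic reasoning

**15 to 14 to 13 (protecting groups).** The phenols are carried as benzyl ethers, which survive the basic, reducing and oxidising steps of the route, so the last disconnection is the two O–benzyl bonds of 14. One step earlier the C6 hydroxyl carries a silyl group (13). A silyl ether is preferred to an ester for two reasons. An ester would have to be removed with base, exposing a free C6 hydroxyl and an enolisable C4 together just after C4 has been corrected. Its carbonyl would also sit within reach of the C4 enolate carbon.

**13 to 12 (C4).** The C4–H bond is the only one that can be exchanged, so the all-trans ketone 13 is traced to its C4 epimer 12. The forward step only has to reach equilibrium, which should favour the isomer with no cis vicinal pair.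

**12 to 11 to 10 (O1–C2, the key disconnection).** Compound 12 is the silyl ether of alcohol 11, the direct product of the ring closure. Cutting O1–C2 of 11 opens the ring to keto diol 10, in which C2 is a methylene group. The cut is made here because C2 is the only position where a cation is stabilised by a para-methoxy ring and can be generated by direct C–H oxidation. One ring, one C–O bond and the C2 stereocentre are formed without any pre-installed leaving group, and the two hydroxymethyl arms need not be differentiated because only C5–OH can close a five-membered ring. The forward reaction must oxidise C2–H once, not twice.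

**10 to 9 (C7 oxidation level).** The ketone is traced to the benzylic carbinol of triol 9. The forward step needs an oxidant that converts a benzylic secondary alcohol and leaves two primary alcohols alone.

**9 to 8 (C5 and C6).** Both hydroxymethyl groups are folded back into the γ-lactone 8, with C5 as the lactone carbonyl and C6 as the lactone CH2. This ties the C3–C4 relationship to a ring in which it can be set reliably.

**8 to 7 and 1 (C4–C7).** The C4–C7 bond is cut as an aldol between the enolate of benzyl lactone 7 and aldehyde 1. The existing C3 substituent directs the new C4 substituent trans, and the aroyl ring is delivered by the same aldehyde that supplies the other ring.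

**7 to 5 to 4 to 1 and 2 (C2–C3 and the absolute configuration).** Lactone 7 comes from half-ester 5 by reduction of the ester and ring closure. Acid 5 comes from alkene 4 by asymmetric hydrogenation, which sets C3, the centre that controls all others. Alkene 4 is the condensation product of aldehyde 1 with diester 2, which forms C2=C3. All carbons of the target thus derive from two equivalents of 1 and one of 2.

## Alternatives that were turned down

**Alternative 1: both aryl rings by double Friedel–Crafts reaction.** The disconnection cuts C7–aryl and C2–aryl and leads to two molecules of the arene A2, 2-methoxyphenyl acetate, and to the chiral core A3, a 2-acetoxy-3-(acetoxymethyl)oxolane-4-carbonyl chloride. In the forward step SnCl4 would ionise the acid chloride of A3 to an acylium ion at C7 and its anomeric acetate to an oxocarbenium ion at C2, and two molecules of A2 would attack para to their methoxy groups. The product is the triacetate A1 of the target; no ring is closed.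

- In its favour: it is the most convergent plan, it uses the identity of the two rings in a single operation, the methoxy group directs to the correct position, and only the deacetylation of A1 remains.
- Against it: A3 holds the C3 and C4 stereocentres and three differentiated oxygen functions, so it needs an asymmetric synthesis of its own, roughly as long as the whole chosen route to the precursor. A2 is only a moderately activated arene, and its intermolecular capture of the C2 oxocarbenium ion must compete with loss of the C3 proton from that cation. The basic deacetylation of A1 would expose a free C6 hydroxyl and an enolisable C4 together.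
- Comparison: on convergence and end-game length this alternative is stronger. The chosen strategy offers instead a precursor assembled from two inexpensive components by established lignan chemistry, and an intramolecular oxygen capture in place of an intermolecular arylation by a weak nucleophile.

**Alternative 2: Prins–pinacol rearrangement.** The disconnection cuts C2–C3 and C4–C5 and leads to the dioxolane A5, a 2,4-diaryl-1,3-dioxolane whose acetal carbon comes from aldehyde 1 and whose quaternary C4 position carries the second aryl group and an (E)-3-benzyloxypropenyl group. In the forward step SnCl4 opens the acetal of A5 to an oxocarbenium ion on O1, and a 2-oxonia-Cope shift forms C2–C3 while the C5–C7 bond breaks. The tin enolate then adds to the new oxocarbenium ion, forming C4–C5 and the ring. The product is the all-trans 4-(3-benzyloxy-4-mesyloxybenzoyl) tetrahydrofuran A4.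

- In its favour: two C–C bonds, the ring and all three stereocentres arise in one step, the chair transition state transfers chirality from the single carbinol centre of A5, and A4 needs no later C4 correction.
- Against it: the ionising centre of A5 is tertiary, benzylic and allylic. With a para-alkoxy group it would ionise and racemise, so that ring must carry a mesylate, which costs a demesylation and a methylation after A4 and means the two rings no longer come from one aldehyde. The [3,3] shift passes through an unsubstituted methylene oxocarbenium ion. The quaternary carbinol centre of A5 must be made enantiopure by an asymmetric synthesis of its own. The alkyl benzyl ether on C6 of A4 prolongs the final hydrogenolysis.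
- Comparison: on stereocontrol at C4 and on bonds formed per step this alternative is stronger. The chosen strategy offers a catalytic asymmetric entry, fewer corrective steps and no electronic re-tuning of one ring.

**Alternative 3: titanocene-mediated radical cyclisation.** The disconnection cuts C3–C4 and leads to the epoxy ether A7, a terminal epoxide tethered through O1 to an aryl propargyl ether. In the forward step Cp2TiCl (trivalent titanium, made from Cp2TiCl2 and zinc dust) opens the epoxide of A7 to the C3 radical, which adds 5-exo-dig to the alkyne and closes the ring. The product is the 4-arylidene tetrahydrofuran A6.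

- In its favour: the radical closure of A7 is mild, tolerates benzyl ethers, gives the 2,3-trans ring reliably and releases C6–OH free. As a ring-forming step it is at least as dependable as the oxidation chosen here.
- Against it: A6 has the wrong oxidation pattern at C4 and C7. Its styrene must be converted into C4–H and C7=O by protection, hydroboration–oxidation and a second oxidation, after which C4 again needs thermodynamic correction. A7 contains an enantiopure, acid-sensitive, electron-rich benzylic epoxy carbinol unit, the usual access to which is a kinetic resolution that discards half the material. Titanium is used stoichiometrically.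
- Comparison: the chosen strategy delivers C7 as the ketone before the ring is closed and uses that ketone to differentiate the two rings, giving a shorter sequence than the one that leads through A6.

Key step: step 7

## Route

**Step 1**
Reactants: 1 3-benzyloxy-4-methoxybenzaldehyde; 2 dimethyl succinate
Product: 4 (E)-4-(3-benzyloxy-4-methoxyphenyl)-3-(methoxycarbonyl)but-3-enoic acid, via paraconic ester lactone 3 (not isolated)
Conditions: NaOMe (2.2 equiv), MeOH, reflux; then aq HCl
Reagents that add atoms: none
Why: Stobbe condensation: the succinate enolate adds to the non-enolisable aldehyde, the aldolate lactonises to 3, and base-induced ring opening gives the half-ester carboxylate, which makes the condensation irreversible and limits it to one aldehyde per succinate; the E acid (aryl trans to the ester) is the usual major isomer and is purified by crystallisation.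

**Step 2**
Reactants: 4 (E)-4-(3-benzyloxy-4-methoxyphenyl)-3-(methoxycarbonyl)but-3-enoic acid
Product: 5 (3R)-4-(3-benzyloxy-4-methoxyphenyl)-3-(methoxycarbonyl)butanoic acid
Conditions: H2 (5 bar), [Rh(cod)((S,S)-Et-DuPhos)]BF4 (0.5 mol%), NaOMe (0.1 equiv), MeOH, rt
Reagents that add atoms: none
Why: Asymmetric hydrogenation of an itaconate-type half-ester: carboxylate and alkene chelate the cationic rhodium centre and the C2-symmetric bisphospholane selects the alkene face, which sets C3 (R); this homogeneous catalyst does not cleave aryl benzyl ethers.

**Step 3**
Reactants: 5 (3R)-4-(3-benzyloxy-4-methoxyphenyl)-3-(methoxycarbonyl)butanoic acid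
Product: 7 (4R)-4-(3-benzyloxy-4-methoxybenzyl)oxolan-2-one, via hydroxy acid 6 (not isolated)
Conditions: KOH (1.0 equiv), EtOH, 0 °C; CaCl2, NaBH4, EtOH, 0 °C to rt; then 2 M HCl, rt
Reagents that add atoms: none
Why: Chemoselective borohydride reduction: Ca(BH4)2 formed in the flask reduces the methyl ester while the potassium carboxylate is inert, and acidification closes hydroxy acid 6 to the γ-lactone; the stereocentre should hold at this low basicity and temperature and ceases to be alpha to a carbonyl once the ester is reduced.

**Step 4**
Reactants: 7 (4R)-4-(3-benzyloxy-4-methoxybenzyl)oxolan-2-one; 1 3-benzyloxy-4-methoxybenzaldehyde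
Product: 8 (3S,4R)-4-(3-benzyloxy-4-methoxybenzyl)-3-[(3-benzyloxy-4-methoxyphenyl)(hydroxy)methyl]oxolan-2-one (both C7 epimers)
Conditions: LiN(i-Pr)2 (1.1 equiv), THF, −78 °C; then 1, −78 °C; aq NH4Cl at −78 °C
Reagents that add atoms: none
Why: Aldol addition of a lactone lithium enolate: the aldehyde approaches the enolate face opposite the adjacent benzyl group, so the new centre (C4 of the target) is set trans to C3; the carbinol configuration at C7 is irrelevant, and the cold quench suppresses retro-aldol cleavage.

**Step 5**
Reactants: 8 (3S,4R)-4-(3-benzyloxy-4-methoxybenzyl)-3-[(3-benzyloxy-4-methoxyphenyl)(hydroxy)methyl]oxolan-2-one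
Product: 9 (2R,3R)-2-[(3-benzyloxy-4-methoxyphenyl)(hydroxy)methyl]-3-(3-benzyloxy-4-methoxybenzyl)butane-1,4-diol (both C7 epimers)
Conditions: LiAlH4 (3 equiv), THF, 0 °C to rt; H2O, aq NaOH work-up
Reagents that add atoms: none
Why: Hydride reduction of the lactone to the 1,4-diol: the lactone carbonyl becomes C5 and the lactone CH2 stays as C6; no stereocentre is touched, and reduction of the lactone at 0 °C should outrun retro-aldol of the aluminium alkoxide.

**Step 6**
Reactants: 9 (2R,3R)-2-[(3-benzyloxy-4-methoxyphenyl)(hydroxy)methyl]-3-(3-benzyloxy-4-methoxybenzyl)butane-1,4-diol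
Product: 10 (2R,3R)-2-(3-benzyloxy-4-methoxybenzoyl)-3-(3-benzyloxy-4-methoxybenzyl)butane-1,4-diol
Conditions: activated MnO2 (15 equiv), CH2Cl2, rt
Reagents that add atoms: none
Why: Surface oxidation by MnO2 is fast for benzylic alcohols and very slow for saturated primary alcohols, so only C7 is oxidised; the neutral medium should spare the β-hydroxy ketone from dehydration and retro-aldol loss of formaldehyde.

**Step 7**
Reactants: 10 (2R,3R)-2-(3-benzyloxy-4-methoxybenzoyl)-3-(3-benzyloxy-4-methoxybenzyl)butane-1,4-diol
Product: 11 (2S,3R,4R)-2-(3-benzyloxy-4-methoxyphenyl)-4-(3-benzyloxy-4-methoxybenzoyl)-3-(hydroxymethyl)oxolane (2,3-trans, 3,4-cis)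
Conditions: DDQ (1.1 equiv), 4 Å MS, CH2Cl2, 0 °C to rt
Reagents that add atoms: none
Why: DDQ forms a charge-transfer complex with the electron-rich 3-benzyloxy-4-methoxybenzyl ring of 10 and removes hydride from C2, the only carbon whose C–H bonds are benzylic to a para-methoxy ring and not attached to oxygen (C7 is already a carbonyl that deactivates its ring, and the O–CH2Ph carbons are benzylic only to unsubstituted phenyl rings). The resulting 4-methoxybenzylic cation is captured by the C5 hydroxyl in a 5-exo-trig closure that forms O1–C2 and the oxolane ring, whereas the C6 hydroxyl could reach C2 only through a four-membered ring. The closest known reaction type is the DDQ oxidative cyclisation of 4-alkoxybenzyl butane-1,4-diols to 2-aryl tetrahydrofuran lignans, a case of quinone-mediated benzylic C–H etherification. The new stereocentre C2 is controlled by C3: in the envelope transition state the aryl group takes the face opposite the C3 hydroxymethyl arm, and because the benzylic C2–O1 bond can re-ionise in the presence of the acidic hydroquinone, the 2,3-trans (2S) isomer should also be the equilibrium product. C3 is untouched, and any drift at C4 is harmless because that centre is equilibrated in step 9. Beyond site selectivity the step must stop after one oxidation, since 11 still has a benzylic, oxygen-bearing C2–H; this is addressed by using barely more than one equivalent of DDQ, excluding water with sieves so that the cation is not diverted to a carbinol and on to a ketone, and keeping the temperature low.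

**Step 8**
Reactants: 11 (2S,3R,4R)-2-(3-benzyloxy-4-methoxyphenyl)-4-(3-benzyloxy-4-methoxybenzoyl)-3-(hydroxymethyl)oxolane
Product: 12 (2S,3R,4R)-2-(3-benzyloxy-4-methoxyphenyl)-4-(3-benzyloxy-4-methoxybenzoyl)-3-[(tert-butyldimethylsilyloxy)methyl]oxolane
Conditions: TBSCl (1.3 equiv), imidazole (2.5 equiv), DMF, 0 °C to rt
Reagents that add atoms: tert-butyldimethylsilyl chloride, CC(C)(C)[Si](C)(C)Cl
Why: Silylation of the primary alcohol removes the hydroxyl that can add to C7 from the cis position; if 11 rests partly in its closed hemiketal form, the open form is silylated and the ring–chain equilibrium follows.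

**Step 9**
Reactants: 12 (2S,3R,4R)-2-(3-benzyloxy-4-methoxyphenyl)-4-(3-benzyloxy-4-methoxybenzoyl)-3-[(tert-butyldimethylsilyloxy)methyl]oxolane
Product: 13 (2S,3R,4S)-2-(3-benzyloxy-4-methoxyphenyl)-4-(3-benzyloxy-4-methoxybenzoyl)-3-[(tert-butyldimethylsilyloxy)methyl]oxolane (all-trans)
Conditions: DBU (0.5 equiv), toluene, rt to 40 °C
Reagents that add atoms: none
Why: Base-mediated epimerisation through the C4 enolate under thermodynamic control: 12 has the C3 arm and the C4 aroyl group cis, 13 has every vicinal pair trans and should dominate at equilibrium. The silyl ether offers the enolate no electrophile and no hemiketal, and ring opening by loss of O1 from C5 is the reverse of a 5-endo-trig closure and is stereoelectronically disfavoured.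

**Step 10**
Reactants: 13 (2S,3R,4S)-2-(3-benzyloxy-4-methoxyphenyl)-4-(3-benzyloxy-4-methoxybenzoyl)-3-[(tert-butyldimethylsilyloxy)methyl]oxolane
Product: 14 (2S,3R,4S)-2-(3-benzyloxy-4-methoxyphenyl)-4-(3-benzyloxy-4-methoxybenzoyl)-3-(hydroxymethyl)oxolane
Conditions: HF·pyridine, pyridine, THF, 0 °C to rt
Reagents that add atoms: none
Why: Fluoride-driven desilylation in a buffered, weakly acidic medium in which C4 does not enolise, so the freed hydroxyl is never exposed to base and the corrected configuration is kept; in the trans isomer the hydroxyl cannot reach C7.

**Step 11**
Reactants: 14 (2S,3R,4S)-2-(3-benzyloxy-4-methoxyphenyl)-4-(3-benzyloxy-4-methoxybenzoyl)-3-(hydroxymethyl)oxolane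
Product: 15 (2S,3R,4S)-2-(3-hydroxy-4-methoxyphenyl)-4-(3-hydroxy-4-methoxybenzoyl)-3-(hydroxymethyl)oxolane (CNP0234761.1)
Conditions: H2 (1 atm), 10% Pd/C, EtOAc, rt; stopped after uptake of 2 equiv H2
Reagents that add atoms: none
Why: Hydrogenolysis of aryl benzyl ethers over palladium: in a neutral aprotic solvent these should cleave faster than the dialkyl benzylic C2–O1 bond and before the electron-rich aryl ketone is reduced; no stereocentre is involved.

## Compound list

1 | 3-benzyloxy-4-methoxybenzaldehyde | COc1ccc(C=O)cc1OCc1ccccc1 | starting material
2 | dimethyl succinate | COC(=O)CCC(=O)OC | starting material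
3 | methyl 2-(3-benzyloxy-4-methoxyphenyl)-5-oxooxolane-3-carboxylate (paraconic ester lactone, racemic mixture of diastereomers) | COC(=O)C1CC(=O)OC1c1ccc(OC)c(OCc2ccccc2)c1 | intermediate
4 | (E)-4-(3-benzyloxy-4-methoxyphenyl)-3-(methoxycarbonyl)but-3-enoic acid | COC(=O)/C(CC(=O)O)=C/c1ccc(OC)c(OCc2ccccc2)c1 | intermediate
5 | (3R)-4-(3-benzyloxy-4-methoxyphenyl)-3-(methoxycarbonyl)butanoic acid | COC(=O)[C@H](Cc1ccc(OC)c(OCc2ccccc2)c1)CC(=O)O | intermediate
6 | (3R)-4-(3-benzyloxy-4-methoxyphenyl)-3-(hydroxymethyl)butanoic acid | OC[C@H](Cc1ccc(OC)c(OCc2ccccc2)c1)CC(=O)O | intermediate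
7 | (4R)-4-(3-benzyloxy-4-methoxybenzyl)oxolan-2-one | O=C1OC[C@H](Cc2ccc(OC)c(OCc3ccccc3)c2)C1 | intermediate
8 | (3S,4R)-4-(3-benzyloxy-4-methoxybenzyl)-3-[(3-benzyloxy-4-methoxyphenyl)(hydroxy)methyl]oxolan-2-one, both carbinol epimers | O=C1OC[C@H](Cc2ccc(OC)c(OCc3ccccc3)c2)[C@H]1C(O)c1ccc(OC)c(OCc2ccccc2)c1 | intermediate
9 | (2R,3R)-2-[(3-benzyloxy-4-methoxyphenyl)(hydroxy)methyl]-3-(3-benzyloxy-4-methoxybenzyl)butane-1,4-diol, both carbinol epimers | COc1ccc(C(O)[C@@H](CO)[C@H](CO)Cc2ccc(OC)c(OCc3ccccc3)c2)cc1OCc1ccccc1 | intermediate
10 | (2R,3R)-2-(3-benzyloxy-4-methoxybenzoyl)-3-(3-benzyloxy-4-methoxybenzyl)butane-1,4-diol | COc1ccc(C(=O)[C@@H](CO)[C@H](CO)Cc2ccc(OC)c(OCc3ccccc3)c2)cc1OCc1ccccc1 | intermediate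
11 | (2S,3R,4R)-2-(3-benzyloxy-4-methoxyphenyl)-4-(3-benzyloxy-4-methoxybenzoyl)-3-(hydroxymethyl)oxolane | COc1ccc(C(=O)[C@H]2CO[C@H](c3ccc(OC)c(OCc4ccccc4)c3)[C@H]2CO)cc1OCc1ccccc1 | intermediate
12 | (2S,3R,4R)-2-(3-benzyloxy-4-methoxyphenyl)-4-(3-benzyloxy-4-methoxybenzoyl)-3-[(tert-butyldimethylsilyloxy)methyl]oxolane | COc1ccc(C(=O)[C@H]2CO[C@H](c3ccc(OC)c(OCc4ccccc4)c3)[C@H]2CO[Si](C)(C)C(C)(C)C)cc1OCc1ccccc1 | intermediate
13 | (2S,3R,4S)-2-(3-benzyloxy-4-methoxyphenyl)-4-(3-benzyloxy-4-methoxybenzoyl)-3-[(tert-butyldimethylsilyloxy)methyl]oxolane | COc1ccc(C(=O)[C@@H]2CO[C@H](c3ccc(OC)c(OCc4ccccc4)c3)[C@H]2CO[Si](C)(C)C(C)(C)C)cc1OCc1ccccc1 | intermediate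
14 | (2S,3R,4S)-2-(3-benzyloxy-4-methoxyphenyl)-4-(3-benzyloxy-4-methoxybenzoyl)-3-(hydroxymethyl)oxolane | COc1ccc(C(=O)[C@@H]2CO[C@H](c3ccc(OC)c(OCc4ccccc4)c3)[C@H]2CO)cc1OCc1ccccc1 | intermediate
15 | (2S,3R,4S)-2-(3-hydroxy-4-methoxyphenyl)-4-(3-hydroxy-4-methoxybenzoyl)-3-(hydroxymethyl)oxolane (CNP0234761.1) | COc1ccc(C(=O)[C@@H]2CO[C@H](c3ccc(OC)c(O)c3)[C@H]2CO)cc1O | target

## Step count and least certain steps

Total step count: 11. Longest linear sequence: 11 steps, from 1 and 2 to 15; aldehyde 1 enters twice, in steps 1 and 4.

**Step 7 (key step).** The most likely failure is over-oxidation: a second hydride abstraction from the product's own C2–H, which is benzylic and now also alpha to oxygen, followed by hydrolytic opening. Diversion of the cation by adventitious water, or capture by the hemiketal hydroxyl of a closed form of 10, would have the same effect. Fallback: separate the C–H oxidation from the ring closure. From 10, TBSCl and imidazole in DMF give the bis(tert-butyldimethylsilyl) ether F1. DDQ in CH2Cl2–AcOH then acetoxylates C2 to the benzylic acetate F2 (both C2 epimers); its C2–H is deactivated by the acetoxy group against a second abstraction, and it has no free hydroxyl that could close. TsOH·H2O in wet MeCN removes both silyl groups and ionises the acetate, and C5–OH closes the ring by an acid-mediated cationic etherification, the classical closure of aryl tetrahydrofuran lignans. The route is rejoined at 11.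

**Step 6.** The most likely failure is a slow heterogeneous oxidation that gives the product time to dehydrate at the β-hydroxy ketone or to lose formaldehyde by retro-aldol cleavage on the basic oxide surface. Fallback: protect, oxidise in solution, deprotect. From 9, TESCl and imidazole in CH2Cl2 at −78 to −40 °C silylate the two primary hydroxyls first and give the bis(triethylsilyl) ether F3. Dess–Martin periodinane buffered with NaHCO3 oxidises the remaining benzylic carbinol to the bis(triethylsilyl) ether of the keto diol F4. PPTS in MeOH removes the silyl groups, and the route is rejoined at 10.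

**Step 9.** The most likely failure is incomplete correction because the equilibrium leaves a substantial share of the 3,4-cis isomer; a stronger base would not change an equilibrium ratio and would invite ring opening by elimination. Fallback: change from single-pass equilibration to a separation-and-recycle loop based on the different behaviour of the two free alcohols. The mixture of 12 and 13 is desilylated under the conditions of step 10. The trans alcohol 14 cannot close onto its ketone, while the cis alcohol 11 can, so the two should differ clearly on silica. 14 continues to step 11 and recovered 11 returns to step 8. No new compound is made.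

**Step 11.** The most likely failure is over-reduction: hydrogenolytic opening of the benzylic C2–O1 bond, or reduction of the aryl ketone to the carbinol and further. Fallback: remove the benzyl groups without hydrogen. From 14, BCl3 with pentamethylbenzene as a non-basic cation scavenger in CH2Cl2 at −78 °C cleaves aryl benzyl ethers by Lewis-acid activation and Friedel–Crafts capture of the benzyl cation. The reaction is quenched cold with methanol so that the C2–O1 bond has no opportunity to ionise, and the route is rejoined at 15. No new compound is made.

## Further compounds

F1 | step 7 | bis(tert-butyldimethylsilyl) ether of keto diol 10, (2R,3R) | COc1ccc(C(=O)[C@@H](CO[Si](C)(C)C(C)(C)C)[C@H](CO[Si](C)(C)C(C)(C)C)Cc2ccc(OC)c(OCc3ccccc3)c2)cc1OCc1ccccc1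
F2 | step 7 | C2 benzylic acetate of F1, both C2 epimers | COc1ccc(C(=O)[C@@H](CO[Si](C)(C)C(C)(C)C)[C@H](CO[Si](C)(C)C(C)(C)C)C(OC(C)=O)c2ccc(OC)c(OCc3ccccc3)c2)cc1OCc1ccccc1
F3 | step 6 | 1,4-bis(triethylsilyl) ether of triol 9, both carbinol epimers | COc1ccc(C(O)[C@@H](CO[Si](CC)(CC)CC)[C@H](CO[Si](CC)(CC)CC)Cc2ccc(OC)c(OCc3ccccc3)c2)cc1OCc1ccccc1
F4 | step 6 | bis(triethylsilyl) ether of keto diol 10 | COc1ccc(C(=O)[C@@H](CO[Si](CC)(CC)CC)[C@H](CO[Si](CC)(CC)CC)Cc2ccc(OC)c(OCc3ccccc3)c2)cc1OCc1ccccc1
F0 | step 9 | none | none
F0 | step 11 | none | none
A1 | alternative 1 | triacetate of the target | COc1ccc(C(=O)[C@@H]2CO[C@H](c3ccc(OC)c(OC(C)=O)c3)[C@H]2COC(C)=O)cc1OC(C)=O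
A2 | alternative 1 | 2-methoxyphenyl acetate | COc1ccccc1OC(C)=O
A3 | alternative 1 | 2-acetoxy-3-(acetoxymethyl)oxolane-4-carbonyl chloride, 3,4-trans as in the target, anomeric mixture | O=C(Cl)[C@@H]1COC(OC(C)=O)[C@H]1COC(C)=O
A4 | alternative 2 | all-trans 2-(3-benzyloxy-4-methoxyphenyl)-3-(benzyloxymethyl)-4-(3-benzyloxy-4-mesyloxybenzoyl)oxolane | CS(=O)(=O)Oc1ccc(C(=O)[C@@H]2CO[C@H](c3ccc(OC)c(OCc4ccccc4)c3)[C@H]2COCc2ccccc2)cc1OCc1ccccc1
A5 | alternative 2 | 2-(3-benzyloxy-4-methoxyphenyl)-4-(3-benzyloxy-4-mesyloxyphenyl)-4-[(E)-3-benzyloxyprop-1-enyl]-1,3-dioxolane, (4R) drawn for a chair with the aryl group equatorial, acetal carbon as formed | COc1ccc(C2OC[C@@](/C=C/COCc3ccccc3)(c3ccc(OS(C)(=O)=O)c(OCc4ccccc4)c3)O2)cc1OCc1ccccc1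
A6 | alternative 3 | 2-aryl-4-arylidene-3-(hydroxymethyl)oxolane, 2,3-trans, alkene drawn Z | COc1ccc(/C=C2\CO[C@H](c3ccc(OC)c(OCc4ccccc4)c3)[C@H]2CO)cc1OCc1ccccc1
A7 | alternative 3 | 3-aryl-prop-2-ynyl ether of (3-benzyloxy-4-methoxyphenyl)(oxiran-2-yl)methanol, epoxide carbon of either configuration | COc1ccc(C#CCO[C@H](c2ccc(OC)c(OCc3ccccc3)c2)C2CO2)cc1OCc1ccccc1
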